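## Structural features

The target is a spiro[4.5]decane in which a cyclohexane (ring B) and a cyclopentane (ring A) share the quaternary carbon C2 (local numbering used throughout: ring B = C1–C6, ring A = C2, C7–C10, side chain C11–C15). Ring B carries a 3-hydroxypropyl arm at C1, a methyl carbinol at C3 and, at C6, an exocyclic tetrasubstituted enal whose CHO is cis to C1. Ring A carries a secondary OH at C7 and, at C8, a 2-substituted (E)-1,3,5-triene (C11–C15) that ends in an allylic acetate and a prenyl terminus. Five stereocentres are contiguous: C1, C2, C3 in ring B (arm, C7 and the C3 hydroxyl all on one face) and C2, C7, C8 in ring A (OH and triene cis, the OH turned towards C1 and away from C3). The fragile parts are the enal (its γ-hydrogen at C1 allows deconjugation and loss of alkene geometry), the triene (acid, light, electrophiles), the allylic acetate (bases, hydrides, zerovalent palladium) and the tertiary carbinol. The real difficulty is the all-carbon spiro centre flanked by stereocentres on three sides, together with a tetrasubstituted alkene of defined geometry that carbonyl olefination cannot set. The key step exploits that C3 (with methyl and oxygen), C4 and C5 are the carbinol end of linalool: a keto ester carbon (C1) is joined to an alkyne carbon (C6), ring B closes, and anti addition across the alkyne puts iodine trans and the CH2O group cis to C1, which is the enal geometry.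

## Logic of the disconnections

39 ⇒ 38 ⇒ 37. No skeletal bond is cut; the enal goes back to the allylic alcohol and four O–H bonds become O–Si bonds. The enal is thereby kept out of every basic or organometallic step. One class of protecting group suffices and comes off in one operation. The forward steps need a fluoride source that spares acetate and triene, and an oxidant that takes only the allylic alcohol among four hydroxyls.

37 ⇒ 28 + 36. The C11–C12 sp2–sp2 bond is cut. The triene then appears only three steps before the end, and its alkene geometries are carried in by 36. The gain is a convergent union of a 22-carbon and a 10-carbon piece. The demand is a neutral coupling of a hindered 1,1-disubstituted enol triflate.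

36 ⇒ 34 + 35; 34 ⇒ 33 ⇒ 29 + 30. The C13–C14 bond and the bond from C15 to the homoprenyl chain are cut. Anti carbomagnesiation of a propargylic alcohol sets the trisubstituted alkene (CH2O cis to C14) in one step from two small commercial pieces. The demand is retention of alkene geometry through iodination and two couplings.

28 ⇒ 26 ⇒ 25 ⇒ 24. The C7–C8 bond is cut, with removal of the hydride at C9. This opens ring A and removes both of its stereocentres, and the acetyl group is the latent 1,1-disubstituted alkene. The forward closure must give the cis aldol and must add to the aldehyde face that turns the oxygen towards C1.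

24 ⇒ 23. The C8=C9 alkene is cut by metathesis logic. The enone is reduced to an allyl group plus a commodity enone. The demand is chemoselectivity for the only monosubstituted alkene.

23 ⇒ 21. The C2–C10 bond is cut. This removes the quaternary centre and leaves an enolisable aldehyde. The forward alkylation must enter anti to the axial groups on C1 and C3.

21 ⇒ 20 ⇒ 19 ⇒ 17 ⇒ 16. The C2–C7 bond is cut (as C=CH2 from a ketone), and so are the two primary C–O bonds. A non-basic one-carbon homologation suits a hindered, epimerisable ketone, and one hydroboration reveals C7–O and the arm hydroxyl together. The demand is differentiation of two primary alcohols.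

16 ⇒ 13 ⇒ 12. The bond from C1 to the arm is cut and the C1–CO2 bond is restored. The keto ester is the only handle that makes C1 nucleophilic, and it then leaves as CO2. The demand is that C1–H is installed on the correct face without migration of the exocyclic alkene.

12 ⇒ 11. The bond from the exocyclic carbon to its methyl group is cut. The demand is coupling with retention at a tetrasubstituted alkenyl iodide.

11 ⇒ 10. The C1–C6 bond is cut; this is the key disconnection. Ring B opens to an acyclic alkynyl keto ester, and the alkene geometry is traced back to anti addition across the alkyne. The demand is a 6-exo carbocyclisation onto an internal alkyne with iodide capture.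

10 ⇒ 8 + 9. The C1–C2 bond is cut. The keto ester comes from an aldehyde without an α-hydrogen and a diazo ester.

8 ⇒ 7 ⇒ 4 ⇒ 3 ⇒ 2 ⇒ 1. The bonds cut are the alkyne–CH2O bond, the alkyne carbon added by homologation, and (in the forward sense) two C=C bonds that are cleaved. The stereocentre C3 and the C3–C5 chain come unchanged from 1. The demand is two chemoselective alkene cleavages (trisubstituted before vinyl, then vinyl beside an alkyne).

## Other disconnections considered

Alternative 1: The cut is the C2–C10 bond together with the C3–O bond, so that ring A grows out of a cyclobutanol. In the forward step the achiral allylic cyclobutanol A1 is epoxidised on its tetrasubstituted alkene by VO(OiPr)3, a chiral bishydroxamic acid and tert-butyl hydroperoxide. The epoxy alcohol opens with a 1,2-shift of a cyclobutane CH2 to C2 and gives the spiro hydroxy ketone A2.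
- In its favour: one catalytic step creates C2 and C3 with the right relative configuration, because the migrating carbon enters anti to the epoxide oxygen (C10 trans, C7 carbonyl cis to the C3 hydroxyl). Absolute configuration comes from a catalyst and not from the optical purity of a terpene. The C7 ketone is placed for a hydroxyl-directed reduction that would turn the carbinol towards C1.
- Against it here: A2 has neither the C1 arm nor the C6 alkylidene. C1 would have to be alkylated at a neopentyl position next to the spiro centre. The tetrasubstituted enal would then come from the C6 ketone by olefination, where nothing decides whether CH3 or CHO ends cis to C1. A triene at C8 would sit α to the ketone and could slip into conjugation. Directed epoxidation of a tetrasubstituted alkene by a tertiary alcohol is a demanding case for the catalyst.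
- Comparison: on the spiro centre Alternative 1 is the better plan (stereospecific migration against the substrate-controlled alkylation of step 15), and it reaches the spiro core in far fewer steps. On absolute control it is at least the equal. The chosen plan is better on what Alternative 1 leaves open: the alkene geometry is fixed mechanistically in step 7 and C1 is functionalised from the start.

Alternative 2: The cuts are C1–C2 and C3–O; the future arm and enal carbons are first held in a seven-membered ring. In the forward step acid ionises the tertiary bis-allylic alcohol of A3 (written here in one plausible form, as a dimethylcarbamate) to a ring-locked allyl cation. The cyclopentylidene alkene attacks its secondary end (C1) through C2, and the carbamate carbonyl oxygen traps the cation at C3, giving the tricyclic carbonate A4. Cleavage of the disubstituted ring alkene of A4 would later release the enal and a three-carbon aldehyde arm.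
- In its favour: ring B and C1, C2, C3 arise in one anti addition across a tetrasubstituted alkene. The enal geometry is enforced by a ring, and the arm arrives with the right length. These two points are solved better than in the chosen plan, which needs an external electrophile for the geometry and several steps for the arm.
- Against it: as drawn, A4 holds the C7 oxygen on the C3 side, since the six-membered carbonate cannot close otherwise. That is the epimer of the target carbinol, so an inversion at a neopentyl carbon (Mitsunobu reaction, or oxidation and re-reduction) would have to follow. A3 needs a tetrasubstituted alkene of defined geometry and a functionalised cycloheptadienol. The cation may also be captured at its tertiary end or eliminate. After cleavage two aldehydes must be told apart, C8 is an unfunctionalised CH2, and the triene is still missing.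
- Comparison: structurally this is the most economical way to ring B, and on paper it equals the chosen plan for C1–C3 control. Mechanistically it rests on the regiochemistry of a cation, where step 7 carries less risk of skeletal side reactions. In step count it probably gains on ring B and loses again on the carbinol inversion and on ring A.

Alternative 3: The cut is C7–C8, the bond that closes ring A, with transfer of a hydrogen from the methyl group on C11. In the forward step Me2AlCl binds the neopentyl aldehyde of the monocyclic precursor A5 (written here in its implied form), and the trisubstituted alkene end of the polyene adds to it in an intramolecular carbonyl-ene reaction to give A6, the bis-silyl ether of the target.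
- In its favour: one step forms ring A, both ring A stereocentres (cis through the bicyclic ene transition state) and the exo-methylene, with the whole skeleton in place. On end-game step economy it is clearly better than the chosen plan, which needs steps 16 to 23 for the same result.
- Against it: the ene donor is the terminus of a conjugated triene next to an ionisable allylic acetate, and the Lewis acid must choose the saturated aldehyde over the enal. Polyene cyclisation, Prins pathways and acetate ionisation compete. Ring B is not addressed: A5 still needs the quaternary C2 with formyl group and a long sensitive chain, so a ring B synthesis such as steps 1 to 15 is still required. The chain would have to be attached by alkylating an aldehyde enolate with an unactivated halide, which is a poor reaction.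
- Comparison: the facial question at the aldehyde relative to ring B is the same as in step 17; here the two plans are equal. The chosen plan forms the same bond by an aldol closure onto the same aldehyde and adds the triene afterwards under neutral coupling conditions. It is longer but less exposed to chemoselectivity problems.

Key step: step 7

Remarks (one line each):
- The Conia-ene substrate carries a tert-butyl rather than an ethyl ester; this spectator change lets the ester leave later without base or strong heating.
- (S)-(+)-Linalool of high enantiomeric purity is assumed to be purchasable; every stereocentre derives from it.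
- In the cyclised keto ester 11 an equatorial ester at C1 is not tenable: allylic 1,3-strain with the cis CH2OSi group forces it axial, cis to the axial OSiEt3. The configuration drawn is still the expected one, but the centre is labile and is set again in step 10.
- The C10 side-chain piece is built from propargyl alcohol and 5-bromo-2-methylpent-2-ene, because carbomagnesiation fixes the trisubstituted alkene geometry in one step.

## Steps

Step 1
Reactants: 1 (S)-(+)-linalool
Product: 2 (3S)-3,7-dimethyl-3-(triethylsilyloxy)octa-1,6-diene
Conditions: TESOTf, 2,6-lutidine, CH2Cl2, −78 → 0 °C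
Reagents that add atoms: triethylsilyl triflate, CC[Si](CC)(CC)OS(=O)(=O)C(F)(F)F
Why: Silylation of a tertiary allylic alcohol with a silyl triflate and a hindered base proceeds without ionisation; the ether later keeps this oxygen from attacking the gold-activated alkyne.

Step 2
Reactants: 2 (3S)-3,7-dimethyl-3-(triethylsilyloxy)octa-1,6-diene
Product: 3 (4S)-4-methyl-4-(triethylsilyloxy)hex-5-enal
Conditions: O3 (1 equiv, Sudan Red 7B end point), pyridine, CH2Cl2, −78 °C
Reagents that add atoms: ozone, [O-][O+]=O
Why: Ozonolysis; electrophilic ozone should cleave the electron-rich trisubstituted alkene well before the vinyl group, which is monosubstituted and next to an electron-withdrawing silyloxy carbon. Pyridine lets the carbonyl oxide collapse to the aldehyde without a separate reduction.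

Step 3
Reactants: 3 (4S)-4-methyl-4-(triethylsilyloxy)hex-5-enal
Product: 4 (3S)-3-methyl-3-(triethylsilyloxy)hept-1-en-6-yne
Conditions: dimethyl (1-diazo-2-oxopropyl)phosphonate, K2CO3, MeOH, 0 °C → rt
Reagents that add atoms: dimethyl (1-diazo-2-oxopropyl)phosphonate, COP(=O)(OC)C(=[N+]=[N-])C(C)=O
Why: Ohira–Bestmann (Seyferth–Gilbert) homologation turns the aldehyde carbon into the future C6; the mild carbonate conditions leave the tertiary silyl ether in place.

Step 4
Reactants: 4 (3S)-3-methyl-3-(triethylsilyloxy)hept-1-en-6-yne
Product: 7 (3S)-8-(tert-butyldimethylsilyloxy)-3-methyl-3-(triethylsilyloxy)oct-1-en-6-yne, via lithium acetylide 5 (not isolated), via lithium alkoxide 6 (not isolated)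
Conditions: n-BuLi, THF, −78 °C; (CH2O)n, −78 °C → rt; TBSCl, DMAP (cat.), rt
Reagents that add atoms: formaldehyde (as paraformaldehyde), C=O; tert-butyldimethylsilyl chloride, CC(C)(C)[Si](C)(C)Cl
Why: Acetylide addition to formaldehyde, then O-silylation of the lithium alkoxide in the same flask; the vinyl group and the silyl ether are inert to n-BuLi at low temperature.

Step 5
Reactants: 7 (3S)-8-(tert-butyldimethylsilyloxy)-3-methyl-3-(triethylsilyloxy)oct-1-en-6-yne
Product: 8 (2S)-7-(tert-butyldimethylsilyloxy)-2-methyl-2-(triethylsilyloxy)hept-5-ynal
Conditions: O3 (1 equiv, Sudan Red 7B end point), pyridine, CH2Cl2, −78 °C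
Reagents that add atoms: ozone, [O-][O+]=O
Why: Ozonolysis of the remaining alkene; alkynes react with ozone far more slowly than alkenes, so the internal alkyne should survive when the addition stops at the end point. The aldehyde has no α-hydrogen and cannot epimerise.

Step 6
Reactants: 8 (2S)-7-(tert-butyldimethylsilyloxy)-2-methyl-2-(triethylsilyloxy)hept-5-ynal; 9 tert-butyl diazoacetate
Product: 10 tert-butyl (4S)-9-(tert-butyldimethylsilyloxy)-4-methyl-3-oxo-4-(triethylsilyloxy)non-7-ynoate
Conditions: SnCl2 (10 mol%), CH2Cl2, rt
Reagents that add atoms: none
Why: Roskamp reaction; the diazo carbon adds to the SnCl2-activated aldehyde and a 1,2-hydride shift with loss of N2 gives the β-keto ester, with the quaternary silyloxy carbon untouched.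

Step 7
Reactants: 10 tert-butyl (4S)-9-(tert-butyldimethylsilyloxy)-4-methyl-3-oxo-4-(triethylsilyloxy)non-7-ynoate
Product: 11 tert-butyl 6-[(E)-2-(tert-butyldimethylsilyloxy)-1-iodoethylidene]-3-methyl-2-oxo-3-(triethylsilyloxy)cyclohexane-1-carboxylate (iodine trans to C1; ester cis to OSiEt3)
Conditions: (Ph3P)AuCl (5 mol%), AgOTf (5 mol%), N-iodosuccinimide (1.2 equiv), CH2Cl2, 0 °C → rt, dark
Reagents that add atoms: N-iodosuccinimide, O=C1CCC(=O)N1I
Why: Cationic (Ph3P)Au+ (monovalent gold, from (Ph3P)AuCl and AgOTf) binds the alkyne, and the enol carbon C1 of the keto ester attacks the nearer alkyne carbon C6 from the face opposite to gold, a Conia-ene carbocyclisation. Ring B closes in the 6-exo-dig mode with the enol double bond inside the forming ring; the vinylgold species is iodinated by N-iodosuccinimide with retention, and direct iodonium activation of the alkyne would lead through the same anti addition to the same alkene. Iodine therefore ends trans to C1 and the CH2OSi group cis to C1, the geometry required once iodine is exchanged for methyl. The closest known reaction types are the gold-catalysed Conia-ene reaction of alkynyl β-keto esters and the iodocarbocyclisation of alkynyl 1,3-dicarbonyl compounds; the internal alkyne and the six-membered ring make this a demanding case. The new stereocentre C1 is enolisable and should settle under thermodynamic control with the ester axial (allylic 1,3-strain with the cis CH2OSi group) and facing the axial OSiEt3 rather than the methyl group; it is not relied on, because C1 is set again in step 10. The step needs C- rather than O-cyclisation of the enol, 6-exo rather than 7-endo attack, and cyclisation rather than plain α-iodination. The fully substituted C3 in the tether favours the folded conformer, attack at the nearer alkyne carbon by the soft enol carbon gives the less strained ring, and an α-iodo keto ester formed on the side is itself an iodonium donor that can re-enter the productive path.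

Step 8
Reactants: 11 iodoalkylidene keto ester
Product: 12 tert-butyl 6-[(Z)-1-(tert-butyldimethylsilyloxy)propan-2-ylidene]-3-methyl-2-oxo-3-(triethylsilyloxy)cyclohexane-1-carboxylate (CH2OSi cis to C1)
Conditions: MeZnCl (3 equiv), Pd(PPh3)4 (5 mol%), THF, 50 °C
Reagents that add atoms: methylzinc chloride, C[Zn]Cl
Why: Negishi coupling with retention of the alkene geometry; one equivalent of the zinc reagent is consumed by the acidic C1–H, and the zinc enolate is protonated again at C1 on work-up.

Step 9
Reactants: 12 methylated keto ester
Product: 13 tert-butyl 1-allyl-6-[(Z)-1-(tert-butyldimethylsilyloxy)propan-2-ylidene]-3-methyl-2-oxo-3-(triethylsilyloxy)cyclohexane-1-carboxylate (configuration at C1 immaterial)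
Conditions: allyl bromide, K2CO3, acetone, 50 °C
Reagents that add atoms: allyl bromide, C=CCBr
Why: C-Alkylation of a cyclic β-keto ester enolate with an allylic halide brings in the three carbons of the arm; quaternisation removes the acidic hydrogen, so the exocyclic alkene can no longer migrate.

Step 10
Reactants: 13 allylated keto ester
Product: 16 allyl ketone (C2 ketone; C1 allyl cis to C3 OSiEt3; exocyclic alkene unchanged), via trimethylsilyl ester 14 (not isolated), via keto acid 15 (not isolated)
Conditions: TMSOTf, 2,6-lutidine, CH2Cl2, 0 °C; aq. citric acid, THF; toluene, 60 °C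
Reagents that add atoms: none
Why: The silyl triflate cleaves the tert-butyl ester by O-silylation and loss of isobutene under conditions that spare the silyl ethers, and the β-keto acid decarboxylates through its enol on gentle warming. Ketonisation at C1 (α-protonation of a dienol is kinetically preferred over γ-protonation) should occur anti to the axial OSiEt3 and place the allyl group cis to it; this is also the more stable epimer (allyl axial by allylic strain, facing oxygen and not methyl).

Step 11
Reactants: 16 allyl ketone
Product: 17 triene with C2 exocyclic methylene (C1 allyl cis to C3 OSiEt3)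
Conditions: Cp2TiMe2, toluene, 75 °C, dark
Reagents that add atoms: dimethyltitanocene, C[Ti](C)(C1C=CC=C1)C1C=CC=C1
Why: Petasis methylenation through a titanium methylidene and an oxatitanacyclobutane is non-basic and suits a hindered, epimerisable α-silyloxy ketone that a phosphorus ylide would enolise; after this step C1 can no longer epimerise.

Step 12
Reactants: 17 triene with C2 exocyclic methylene
Product: 19 diol (arm CH2CH2CH2OH at C1; CH2OH at C2; C2 configuration not controlled), via bis-borane 18 (not isolated)
Conditions: 9-BBN (4 equiv), THF, rt → 60 °C; H2O2, aq. NaOH, 0 °C → rt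
Reagents that add atoms: hydrogen peroxide, OO
Why: Anti-Markovnikov hydroboration–oxidation; 9-BBN adds to the monosubstituted and the 1,1-disubstituted alkene and leaves the tetrasubstituted one. The C2 centre formed here does not matter because it is enolised in step 15.

Step 13
Reactants: 19 diol
Product: 20 mono-silyl ether (arm OTBS; C7 hydroxyl free)
Conditions: TBSCl (1.05 equiv), imidazole, CH2Cl2, −20 °C
Reagents that add atoms: tert-butyldimethylsilyl chloride, CC(C)(C)[Si](C)(C)Cl
Why: Steric differentiation of two primary alcohols; the arm hydroxyl is unhindered, whereas the C7 hydroxyl sits on a carbon attached to C2, between a quaternary and a tertiary centre.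

Step 14
Reactants: 20 mono-silyl ether
Product: 21 aldehyde (C7 formyl on C2; C2 epimers)
Conditions: Dess–Martin periodinane, NaHCO3, CH2Cl2, 0 °C → rt
Reagents that add atoms: none
Why: Dess–Martin oxidation under buffered, near-neutral conditions gives the α-branched aldehyde without β-elimination of the silyloxy group.

Step 15
Reactants: 21 aldehyde
Product: 23 quaternary aldehyde (C2 bears formyl C7 cis to the C1 arm and to OSiEt3; allyl trans to both), via potassium enolate 22 (not isolated)
Conditions: KN(SiMe3)2, THF, −78 °C; allyl iodide, −78 → −30 °C
Reagents that add atoms: allyl iodide, C=CCI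
Why: C-Allylation of an α,α-disubstituted aldehyde enolate (any O-allyl enol ether would converge by Claisen rearrangement). With the C1 arm axial (allylic strain) and the C3 OSiEt3 axial on the same face, the electrophile should enter from the opposite face; C10 then lies trans and the formyl carbon cis to both, as in the target.

Step 16
Reactants: 23 quaternary aldehyde
Product: 24 (E)-enone aldehyde (C2 bears CH2CH=CHC(O)CH3 and CHO)
Conditions: second-generation Hoveyda–Grubbs catalyst (5 mol%), methyl vinyl ketone (5 equiv), CH2Cl2, 40 °C
Reagents that add atoms: methyl vinyl ketone, CC(=O)C=C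
Why: Cross-metathesis of the only monosubstituted alkene with an electron-poor enone partner gives the (E)-enone; the tetrasubstituted alkene and the aldehyde take no part.

Step 17
Reactants: 24 (E)-enone aldehyde
Product: 25 spiro hydroxy ketone (ring A closed; C7 OH and C8 acetyl cis; OH on the C1 side)
Conditions: [(Ph3P)CuH]6 (0.35 equiv), toluene, −40 → 0 °C; aq. NH4Cl
Reagents that add atoms: none
Why: Reductive aldol cyclisation; copper hydride adds to C9 and the copper enolate closes on the aldehyde (5-exo-trig, enolate exocyclic) through a closed chair-like transition state, which gives the cis β-hydroxy ketone. The aldehyde oxygen with its copper should turn towards the C1–H flank and away from the fully substituted, silyloxy-bearing C3 (steric and dipole repulsion), which puts the C7 hydroxyl on the C1 side.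

Step 18
Reactants: 25 spiro hydroxy ketone
Product: 26 C7 triethylsilyl ether of 25
Conditions: TESOTf, 2,6-lutidine, CH2Cl2, −78 °C
Reagents that add atoms: triethylsilyl triflate, CC[Si](CC)(CC)OS(=O)(=O)C(F)(F)F
Why: Low-temperature silylation of the hindered secondary alcohol; it blocks retro-aldol and elimination in the next step and gives a group that fluoride removes easily at the end.

Step 19
Reactants: 26 silylated methyl ketone
Product: 28 enol triflate (C8–C(OTf)=CH2), via potassium enolate 27 (not isolated)
Conditions: KN(SiMe3)2, THF, −78 °C; PhNTf2, −78 → 0 °C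
Reagents that add atoms: N-phenylbis(trifluoromethanesulfonimide), O=S(=O)(N(c1ccccc1)S(=O)(=O)C(F)(F)F)C(F)(F)F
Why: Kinetic deprotonation of the methyl ketone on the methyl side by a hindered amide base, then O-triflation, gives the terminal enol triflate; the C8 stereocentre is not touched.

Step 20
Reactants: 29 propargyl alcohol; 30 5-bromo-2-methylpent-2-ene
Product: 33 (Z)-3-iodo-2-(4-methylpent-3-enyl)prop-2-en-1-ol, via homoprenylmagnesium bromide 31 (not isolated), via alkenylmagnesium chelate 32 (not isolated)
Conditions: Mg, THF (30, 2.5 equiv); 29, CuI (10 mol%), Et2O, 0 °C → reflux; I2, −40 → 0 °C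
Reagents that add atoms: iodine, II
Why: Copper-catalysed anti carbomagnesiation of propargyl alcohol; the magnesium alkoxide directs the alkyl group to C15 and magnesium to C14, cis to CH2O in a five-membered chelate, and iodine replaces magnesium with retention.

Step 21
Reactants: 33 (Z)-3-iodo-2-(4-methylpent-3-enyl)prop-2-en-1-ol
Product: 34 (Z)-3-iodo-2-(4-methylpent-3-enyl)prop-2-enyl acetate
Conditions: Ac2O, pyridine, DMAP (cat.), CH2Cl2, 0 °C
Reagents that add atoms: acetic anhydride, CC(=O)OC(C)=O
Why: Acetylation of a primary allylic alcohol; the acetate is now in place and meets no base or hydride in the later steps.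

Step 22
Reactants: 34 (Z)-3-iodo-2-(4-methylpent-3-enyl)prop-2-enyl acetate; 35 (E)-1,2-bis(tributylstannyl)ethene
Product: 36 (2Z,4E)-2-(4-methylpent-3-enyl)-5-(tributylstannyl)penta-2,4-dienyl acetate
Conditions: 35 (3 equiv), PdCl2(MeCN)2 (5 mol%), DMF, rt
Reagents that add atoms: none
Why: Stille coupling of an alkenyl iodide at room temperature; the excess of bis-stannane ensures mono-coupling, with retention at both alkenes.

Step 23
Reactants: 28 enol triflate; 36 dienylstannane
Product: 37 fully protected triene (target with arm OTBS; C6 CH2OTBS; C3 OSiEt3; C7 OSiEt3)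
Conditions: Pd(PPh3)4 (10 mol%), LiCl, CuCl, DMSO, rt → 50 °C
Reagents that add atoms: none
Why: Stille coupling of an enol triflate, with LiCl and CuCl to speed transmetalation for the hindered partner; it forms the C11–C12 bond under neutral conditions with retention of every alkene geometry.

Step 24
Reactants: 37 fully protected triene
Product: 38 tetraol (C6 exocyclic CH2OH; all other groups as in the target)
Conditions: HF·pyridine, pyridine, THF, 0 °C → rt
Reagents that add atoms: none
Why: Fluoride desilylation buffered with pyridine removes all four silyl ethers and leaves the acetate, the triene and the tertiary alcohol intact.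

Step 25
Reactants: 38 tetraol
Product: 39 target CNP0205332.1
Conditions: MnO2, CH2Cl2, rt
Reagents that add atoms: none
Why: MnO2 oxidises only the allylic alcohol; the homoallylic C7 hydroxyl, the saturated primary alcohol and the tertiary alcohol are not oxidised, and the alkene geometry set in step 7 is kept.

## Compound list

1 | (S)-(+)-linalool | C=C[C@@](C)(O)CCC=C(C)C | starting material
2 | (3S)-3,7-dimethyl-3-(triethylsilyloxy)octa-1,6-diene | C=C[C@@](C)(O[Si](CC)(CC)CC)CCC=C(C)C | intermediate
3 | (4S)-4-methyl-4-(triethylsilyloxy)hex-5-enal | C=C[C@@](C)(O[Si](CC)(CC)CC)CCC=O | intermediate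
4 | (3S)-3-methyl-3-(triethylsilyloxy)hept-1-en-6-yne | C=C[C@@](C)(O[Si](CC)(CC)CC)CCC#C | intermediate
5 | lithium acetylide of 4 | C=C[C@@](C)(O[Si](CC)(CC)CC)CCC#C[Li] | intermediate
6 | lithium alkoxide of the propargylic alcohol from 5 and formaldehyde | C=C[C@@](C)(O[Si](CC)(CC)CC)CCC#CCO[Li] | intermediate
7 | (3S)-8-(tert-butyldimethylsilyloxy)-3-methyl-3-(triethylsilyloxy)oct-1-en-6-yne | C=C[C@@](C)(O[Si](CC)(CC)CC)CCC#CCO[Si](C)(C)C(C)(C)C | intermediate
8 | (2S)-7-(tert-butyldimethylsilyloxy)-2-methyl-2-(triethylsilyloxy)hept-5-ynal | O=C[C@@](C)(O[Si](CC)(CC)CC)CCC#CCO[Si](C)(C)C(C)(C)C | intermediate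
9 | tert-butyl diazoacetate | CC(C)(C)OC(=O)C=[N+]=[N-] | starting material
10 | tert-butyl (4S)-9-(tert-butyldimethylsilyloxy)-4-methyl-3-oxo-4-(triethylsilyloxy)non-7-ynoate (key-step precursor) | CC(C)(C)OC(=O)CC(=O)[C@@](C)(O[Si](CC)(CC)CC)CCC#CCO[Si](C)(C)C(C)(C)C | intermediate
11 | ring B keto ester with (E)-iodoalkylidene: iodine trans to C1, CH2OTBS cis to C1, ester cis to OSiEt3 (key-step product) | CC(C)(C)OC(=O)[C@H]1C(=O)[C@@](C)(O[Si](CC)(CC)CC)CC/C1=C(\I)CO[Si](C)(C)C(C)(C)C | intermediate
12 | methylated keto ester: exocyclic C(CH3)CH2OTBS, CH2O cis to C1 | CC(C)(C)OC(=O)[C@H]1C(=O)[C@@](C)(O[Si](CC)(CC)CC)CC/C1=C(\C)CO[Si](C)(C)C(C)(C)C | intermediate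
13 | C1-allylated keto ester (C1 quaternary, configuration not specified) | CC(C)(C)OC(=O)C1(CC=C)C(=O)[C@@](C)(O[Si](CC)(CC)CC)CC/C1=C(\C)CO[Si](C)(C)C(C)(C)C | intermediate
14 | trimethylsilyl ester of 15 | C[Si](C)(C)OC(=O)C1(CC=C)C(=O)[C@@](C)(O[Si](CC)(CC)CC)CC/C1=C(\C)CO[Si](C)(C)C(C)(C)C | intermediate
15 | β-keto acid (C1 allyl, C1 carboxylic acid) | OC(=O)C1(CC=C)C(=O)[C@@](C)(O[Si](CC)(CC)CC)CC/C1=C(\C)CO[Si](C)(C)C(C)(C)C | intermediate
16 | allyl ketone: C2 ketone, C1 allyl cis to C3 OSiEt3 | C=CC[C@H]1C(=O)[C@@](C)(O[Si](CC)(CC)CC)CC/C1=C(\C)CO[Si](C)(C)C(C)(C)C | intermediate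
17 | methylenated triene: C2=CH2, C1 allyl cis to C3 OSiEt3 | C=CC[C@H]1C(=C)[C@@](C)(O[Si](CC)(CC)CC)CC/C1=C(\C)CO[Si](C)(C)C(C)(C)C | intermediate
18 | bis(9-borabicyclononyl) adduct of 17 (boron on the arm terminus and on the C2 CH2; C2 unspecified) | B1(CCC[C@H]2C(CB3C4CCCC3CCC4)[C@@](C)(O[Si](CC)(CC)CC)CC/C2=C(\C)CO[Si](C)(C)C(C)(C)C)C5CCCC1CCC5 | intermediate
19 | diol: C1 3-hydroxypropyl, C2 hydroxymethyl (C2 unspecified) | OCCC[C@H]1C(CO)[C@@](C)(O[Si](CC)(CC)CC)CC/C1=C(\C)CO[Si](C)(C)C(C)(C)C | intermediate
20 | mono-silyl ether: arm OTBS, C2 hydroxymethyl free (C2 unspecified) | CC(C)(C)[Si](C)(C)OCCC[C@H]1C(CO)[C@@](C)(O[Si](CC)(CC)CC)CC/C1=C(\C)CO[Si](C)(C)C(C)(C)C | intermediate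
21 | aldehyde: C2 formyl (C2 unspecified) | CC(C)(C)[Si](C)(C)OCCC[C@H]1C(C=O)[C@@](C)(O[Si](CC)(CC)CC)CC/C1=C(\C)CO[Si](C)(C)C(C)(C)C | intermediate
22 | potassium enolate of 21 (exocyclic at C2) | CC(C)(C)[Si](C)(C)OCCC[C@H]1C(=C[O-])[C@@](C)(O[Si](CC)(CC)CC)CC/C1=C(\C)CO[Si](C)(C)C(C)(C)C.[K+] | intermediate
23 | quaternary aldehyde: C2 formyl cis to C1 arm and C3 OSiEt3, C2 allyl trans | CC(C)(C)[Si](C)(C)OCCC[C@H]1[C@@](CC=C)(C=O)[C@@](C)(O[Si](CC)(CC)CC)CC/C1=C(\C)CO[Si](C)(C)C(C)(C)C | intermediate
24 | (E)-enone aldehyde: C2 bears CHO and CH2CH=CHC(O)CH3 | CC(C)(C)[Si](C)(C)OCCC[C@H]1[C@@](C/C=C/C(C)=O)(C=O)[C@@](C)(O[Si](CC)(CC)CC)CC/C1=C(\C)CO[Si](C)(C)C(C)(C)C | intermediate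
25 | spiro hydroxy ketone: ring A closed, C7 OH and C8 acetyl cis, OH on the C1 side | CC(=O)[C@@H]1CC[C@]2([C@H](CCCO[Si](C)(C)C(C)(C)C)/C(=C(/C)CO[Si](C)(C)C(C)(C)C)CC[C@]2(C)O[Si](CC)(CC)CC)[C@@H]1O | intermediate
26 | C7 triethylsilyl ether of 25 | CC(=O)[C@@H]1CC[C@]2([C@H](CCCO[Si](C)(C)C(C)(C)C)/C(=C(/C)CO[Si](C)(C)C(C)(C)C)CC[C@]2(C)O[Si](CC)(CC)CC)[C@@H]1O[Si](CC)(CC)CC | intermediate
27 | potassium enolate of 26 (methyl side) | [K+].[O-]C(=C)[C@@H]1CC[C@]2([C@H](CCCO[Si](C)(C)C(C)(C)C)/C(=C(/C)CO[Si](C)(C)C(C)(C)C)CC[C@]2(C)O[Si](CC)(CC)CC)[C@@H]1O[Si](CC)(CC)CC | intermediate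
28 | enol triflate: C8–C(OTf)=CH2 | C=C(OS(=O)(=O)C(F)(F)F)[C@@H]1CC[C@]2([C@H](CCCO[Si](C)(C)C(C)(C)C)/C(=C(/C)CO[Si](C)(C)C(C)(C)C)CC[C@]2(C)O[Si](CC)(CC)CC)[C@@H]1O[Si](CC)(CC)CC | intermediate
29 | propargyl alcohol | C#CCO | starting material
30 | 5-bromo-2-methylpent-2-ene | CC(C)=CCCBr | starting material
31 | homoprenylmagnesium bromide | CC(C)=CCC[Mg]Br | intermediate
32 | alkenylmagnesium chelate (magnesium on C14 cis to CH2O) | Br[Mg]OC/C(CCC=C(C)C)=C\[Mg]Br | intermediate
33 | (Z)-3-iodo-2-(4-methylpent-3-enyl)prop-2-en-1-ol | OC/C(CCC=C(C)C)=C\I | intermediate
34 | (Z)-3-iodo-2-(4-methylpent-3-enyl)prop-2-enyl acetate | CC(=O)OC/C(CCC=C(C)C)=C\I | intermediate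
35 | (E)-1,2-bis(tributylstannyl)ethene | CCCC[Sn](CCCC)(CCCC)/C=C/[Sn](CCCC)(CCCC)CCCC | starting material
36 | (2Z,4E)-2-(4-methylpent-3-enyl)-5-(tributylstannyl)penta-2,4-dienyl acetate | CCCC[Sn](CCCC)(CCCC)/C=C/C=C(\COC(C)=O)CCC=C(C)C | intermediate
37 | fully protected triene: arm OTBS, C6 exocyclic CH2OTBS, C3 OSiEt3, C7 OSiEt3 | C=C(/C=C/C=C(/CCC=C(C)C)COC(C)=O)[C@@H]1CC[C@]2([C@H](CCCO[Si](C)(C)C(C)(C)C)/C(=C(/C)CO[Si](C)(C)C(C)(C)C)CC[C@]2(C)O[Si](CC)(CC)CC)[C@@H]1O[Si](CC)(CC)CC | intermediate
38 | tetraol: C6 exocyclic C(CH3)CH2OH, otherwise as the target | C=C(/C=C/C=C(/CCC=C(C)C)COC(C)=O)[C@@H]1CC[C@]2([C@H](CCCO)/C(=C(/C)CO)CC[C@]2(C)O)[C@@H]1O | intermediate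
39 | CNP0205332.1 | C=C(/C=C/C=C(/CCC=C(C)C)COC(C)=O)[C@@H]1CC[C@]2([C@H](CCCO)/C(=C(/C)C=O)CC[C@]2(C)O)[C@@H]1O | target

## Step count and least certain steps

Total step count: 25 (22 in the main line, 3 for the side-chain stannane). Longest linear sequence: 22 steps (steps 1–19 and 23–25).

Step 7 (key step). What may go wrong: O-cyclisation of the enol, plain α-iodination without ring closure, slow attack on the internal alkyne, or acid-promoted loss of the tert-butyl ester. Fallback: starting from 10, the titanium enolate is formed with Ti(OtBu)4 in CH2Cl2 and treated with I2. The alkyne is then activated as an iodonium ion without gold, the enolate carbon again adds anti, and the route is rejoined at 11. This fallback makes no compound outside the list (F0).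

Step 10. What may go wrong: migration of the exocyclic alkene into conjugation with the ketone while the enol ketonises (which would also erase the geometry from step 7), or protonation of C1 from the wrong face. Fallback: starting from 12, steps 9 and 10 are replaced. Transesterification with allyl alcohol in toluene at 110 °C (through the acyl ketene) gives the allyl keto ester F1. Pd(PPh3)4 in THF at room temperature then effects a Tsuji-type decarboxylative allylation: the palladium enolate formed by loss of CO2 is allylated at C1 under neutral conditions and without a free enol. A brief treatment with DBU would bring C1 to the axial, cis epimer if needed. The route is rejoined at 16.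

Step 15. What may go wrong: β-elimination of the silyloxy group from the aldehyde enolate, O-allylation, or poor facial selectivity at C2. Fallback: starting from 21, hydroxylamine hydrochloride and pyridine give the oxime F2, which is dehydrated with Burgess reagent to the nitrile F3. The nitrile anion (LiN(iPr)2, THF, −78 °C) alkylates only on carbon and is less prone to elimination; with allyl bromide it gives the quaternary nitrile F4 under the same facial control. iBu2AlH in toluene at −78 °C, followed by mild hydrolysis, returns the route to 23.

Step 17. What may go wrong: closure on the other face of the aldehyde (both ring A centres then wrong relative to ring B), or plain 1,2-reduction of the aldehyde. Fallback: starting from 23, cross-metathesis with allyltrimethylsilane (second-generation Hoveyda–Grubbs catalyst) gives the allylsilane F5. BF3·OEt2 at −78 °C then closes ring A by a Hosomi–Sakurai allylation through an open transition state without a metal chelate, giving the vinyl cyclopentanol F6. Wacker oxidation (PdCl2, CuCl, O2, DMF/H2O) of the vinyl group returns the route to 25.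

Step 23. What may go wrong: slow transmetalation between the hindered enol triflate and the large dienylstannane, with protodestannylation, homocoupling or isomerisation of the triene. Fallback: starting from 28, the order of bond formation is reversed. Coupling with 35 (Pd(PPh3)4, LiCl, THF) gives the ring-bound dienylstannane F7, and a second Stille coupling with the more reactive alkenyl iodide 34 (PdCl2(MeCN)2, DMF, rt) forms the C13–C14 bond last and returns the route to 37.

## Further compounds

F0 | step 7 | none | none
F1 | step 10 | allyl ester analogue of 12 (allyl keto ester) | C=CCOC(=O)[C@H]1C(=O)[C@@](C)(O[Si](CC)(CC)CC)CC/C1=C(\C)CO[Si](C)(C)C(C)(C)C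
F2 | step 15 | oxime of 21 | CC(C)(C)[Si](C)(C)OCCC[C@H]1C(C=NO)[C@@](C)(O[Si](CC)(CC)CC)CC/C1=C(\C)CO[Si](C)(C)C(C)(C)C
F3 | step 15 | nitrile from 21 (C2 cyano, C2 unspecified) | CC(C)(C)[Si](C)(C)OCCC[C@H]1C(C#N)[C@@](C)(O[Si](CC)(CC)CC)CC/C1=C(\C)CO[Si](C)(C)C(C)(C)C
F4 | step 15 | quaternary nitrile (C2 cyano cis to C1 arm, C2 allyl trans) | CC(C)(C)[Si](C)(C)OCCC[C@H]1[C@@](CC=C)(C#N)[C@@](C)(O[Si](CC)(CC)CC)CC/C1=C(\C)CO[Si](C)(C)C(C)(C)C
F5 | step 17 | allylsilane aldehyde (C2 bears CHO and CH2CH=CHCH2SiMe3) | CC(C)(C)[Si](C)(C)OCCC[C@H]1[C@@](C/C=C/C[Si](C)(C)C)(C=O)[C@@](C)(O[Si](CC)(CC)CC)CC/C1=C(\C)CO[Si](C)(C)C(C)(C)C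
F6 | step 17 | vinyl cyclopentanol (C8 vinyl cis to C7 OH) | C=C[C@@H]1CC[C@]2([C@H](CCCO[Si](C)(C)C(C)(C)C)/C(=C(/C)CO[Si](C)(C)C(C)(C)C)CC[C@]2(C)O[Si](CC)(CC)CC)[C@@H]1O
F7 | step 23 | ring-bound (E)-dienylstannane (C8–C(=CH2)–CH=CH–SnBu3) | CCCC[Sn](CCCC)(CCCC)/C=C/C(=C)[C@@H]1CC[C@]2([C@H](CCCO[Si](C)(C)C(C)(C)C)/C(=C(/C)CO[Si](C)(C)C(C)(C)C)CC[C@]2(C)O[Si](CC)(CC)CC)[C@@H]1O[Si](CC)(CC)CC
A1 | alternative 1 | 1-(cyclohexenyl)cyclobutanol ketal, substrate of the epoxidation and ring expansion | CC1=C(C2(O)CCC2)CC3(OCCO3)CC1
A2 | alternative 1 | spiro hydroxy ketone ketal | O=C1CCC[C@]12CC3(OCCO3)CC[C@]2(C)O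
A3 | alternative 2 | cycloheptadienol tethered to a cyclopentylidene dimethylcarbamate (one plausible form of the cyclisation substrate) | CC1(O)C=CCCC=C1CC/C(C)=C2\[C@@H](OC(=O)N(C)C)CCC2
A4 | alternative 2 | spiro tricyclic diene with cyclic carbonate | C1CC[C@]2([C@@H]3CCC=CC(C)=C3CC[C@]2(C)O4)[C@H]1OC4=O
A5 | alternative 3 | monocyclic dialdehyde precursor of the carbonyl-ene closure (implied form) | O=C[C@]1(CC/C=C(C)/C=C/C=C(/CCC=C(C)C)COC(C)=O)[C@H](CCCO[Si](C)(C)C(C)(C)C)/C(=C(/C)C=O)CC[C@]1(C)O[Si](CC)(CC)CC
A6 | alternative 3 | bis-silyl ether of the target | C=C(/C=C/C=C(/CCC=C(C)C)COC(C)=O)[C@@H]1CC[C@]2([C@H](CCCO[Si](C)(C)C(C)(C)C)/C(=C(/C)C=O)CC[C@]2(C)O[Si](CC)(CC)CC)[C@@H]1O
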